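The route rests on disconnecting the C12=C14 chloromethylene (numbering: C1 terminal CHCl, C13 benzylic CH2, C14 the ClCH= carbon on C12). Because the C10 oxygen and the C14 chlorine sit cis across C12=C14, a six-membered ring O–C10–C11–C12=C14–B can hold boron where chlorine must end up. One operation, boronate tethering of the C10 alcohol followed by ring-closing metathesis, forges C12=C14 with fixed geometry; copper-mediated chlorodeboronation then opens the ring. The precursor is the (10R)-homoallylic alcohol with a 2-benzylallyl terminus, the (E)-chloroalkene and the C4 acetate of the target already in place, made from desymmetrised cis-3,5-dimethylcyclohexanone by enolate alkylation, Baeyer–Villiger ring expansion and one-carbon homologation.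

Key step: step 11

Assumption: lithium (R,R)-bis(1-phenylethyl)amide is taken to remove the axial α-hydrogen next to the R-configured methine of the meso ketone, by analogy with its sense toward 4-substituted cyclohexanones; if the sense proves opposite, the (S,S)-amide is used.

Remark on the precursor: the C4 oxygen is carried through as the acetate that the target keeps, so no protecting group has to be removed after the key step, and any acetate lost during chlorodeboronation is restored by the final acetylation.

Step 1
Reactants: 1 3,5-dimethylcyclohex-2-en-1-one (racemic)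
Product: 2 cis-3,5-dimethylcyclohexan-1-one (meso, 3R,5S)
Conditions: H2 (1 atm), 10% Pd/C, EtOAc, rt; fractional distillation
Reagents that add atoms: none
Why: Catalytic hydrogenation should deliver hydrogen to the enone C=C from the ring face away from the C5 methyl, so the diequatorial cis (meso) ketone should predominate and residual trans isomer is removed by distillation.

Step 2
Reactants: 2 cis-3,5-dimethylcyclohexan-1-one; 3 (E)-1,3-dichloropropene
Product: 5 (2S,3R,5S)-2-[(2E)-3-chloroprop-2-en-1-yl]-3,5-dimethylcyclohexan-1-one, via lithium enolate 4 (not isolated)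
Conditions: (R,R)-bis(1-phenylethyl)amine, n-BuLi (1.0 equiv), LiCl, THF, −78 °C; 2 (1.05 equiv), −100 °C to −78 °C; then DMPU, 3, Bu4NI (cat.), −78 °C to −30 °C; aq. NH4Cl
Reagents that add atoms: none
Why: Enantioselective deprotonation of the meso ketone by the C2-symmetric chiral lithium amide in the presence of LiCl removes one of the two enantiotopic axial α-hydrogens and so fixes both methyl-bearing centres (later C5 and C7) by desymmetrisation; the regiodefined lithium enolate is then alkylated in the same flask by SN2 displacement at the allylic chloride of 3 (the vinylic chloride is inert), trans to the neighbouring C3 methyl, to give the all-equatorial ketone, which is also the thermodynamic C2 epimer, so the later C4 centre follows from substrate control.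

Step 3
Reactants: 5 (2S,3R,5S)-2-[(2E)-3-chloroprop-2-en-1-yl]-3,5-dimethylcyclohexan-1-one
Product: 6 (4S,6R,7S)-7-[(2E)-3-chloroprop-2-en-1-yl]-4,6-dimethyloxepan-2-one
Conditions: mCPBA, NaHCO3, CH2Cl2, 0 °C to rt
Reagents that add atoms: 3-chloroperoxybenzoic acid, O=C(OO)c1cccc(Cl)c1
Why: Baeyer–Villiger oxidation in which the more substituted α-carbon migrates with retention of configuration, while the electron-poor chloroalkene should be epoxidised far more slowly than the ketone is oxidised.

Step 4
Reactants: 6 (4S,6R,7S)-7-[(2E)-3-chloroprop-2-en-1-yl]-4,6-dimethyloxepan-2-one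
Product: 7 (4S,6R,7S)-7-[(2E)-3-chloroprop-2-en-1-yl]-4,6-dimethyloxepan-2-ol (lactol, mixture of C2 epimers)
Conditions: i-Bu2AlH (1.1 equiv), CH2Cl2, −78 °C; aq. potassium sodium tartrate
Reagents that add atoms: none
Why: Partial reduction of a lactone, since the tetrahedral O-aluminated hemiacetal is stable at −78 °C and releases the lactol (in equilibrium with the open hydroxy aldehyde) only on work-up.

Step 5
Reactants: 7 (4S,6R,7S)-7-[(2E)-3-chloroprop-2-en-1-yl]-4,6-dimethyloxepan-2-ol
Product: 8 (1E,4S,5R,7R)-1-chloro-10-methoxy-5,7-dimethyldeca-1,9-dien-4-ol (9E/9Z mixture)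
Conditions: Ph3P(CH2OMe)Cl (3 equiv), KN(SiMe3)2, THF, 0 °C to rt
Reagents that add atoms: (methoxymethyl)triphenylphosphonium chloride, COC[P+](c1ccccc1)(c1ccccc1)c1ccccc1.[Cl-]
Why: Wittig methoxymethylenation of the open-chain aldehyde tautomer, for which excess ylide tolerates the free hydroxyl, adds the C10 carbon as an enol ether whose geometry is irrelevant.

Step 6
Reactants: 8 (1E,4S,5R,7R)-1-chloro-10-methoxy-5,7-dimethyldeca-1,9-dien-4-ol
Product: 9 (1E,4S,5R,7R)-1-chloro-10-methoxy-5,7-dimethyldeca-1,9-dien-4-yl acetate (9E/9Z mixture)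
Conditions: Ac2O, pyridine, DMAP (cat.), CH2Cl2, rt
Reagents that add atoms: acetic anhydride, CC(=O)OC(C)=O
Why: DMAP-catalysed acylation installs at C4 the acetate that the target keeps, and the basic medium leaves the acid-labile enol ether intact.

Step 7
Reactants: 9 (1E,4S,5R,7R)-1-chloro-10-methoxy-5,7-dimethyldeca-1,9-dien-4-yl acetate
Product: 10 (1E,4S,5R,7R)-1-chloro-5,7-dimethyl-10-oxodec-1-en-4-yl acetate
Conditions: 1 M aq. HCl, THF, rt
Reagents that add atoms: water, O
Why: Acid-catalysed enol ether hydrolysis (protonation at C9, hemiacetal collapse) frees the C10 aldehyde under conditions the secondary acetate and the chloroalkene tolerate, and no stereocentre is α to the new carbonyl.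

Step 8
Reactants: 11 3-chloro-2-(chloromethyl)prop-1-ene; 12 phenylmagnesium bromide
Product: 13 [2-(chloromethyl)prop-2-en-1-yl]benzene (2-benzylallyl chloride)
Conditions: 12 (1 equiv) added to 11 (3 equiv), CuI (5 mol%), THF, −20 °C to 0 °C; distillation
Reagents that add atoms: none
Why: Copper-catalysed Grignard allylic substitution, in which SN2 and SN2' paths give the same product because 11 is symmetric and the excess of 11 suppresses double arylation.

Step 9
Reactants: 13 [2-(chloromethyl)prop-2-en-1-yl]benzene
Product: 15 tributyl(2-benzylprop-2-en-1-yl)stannane, via allylic Grignard reagent 14 (not isolated)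
Conditions: Mg turnings, Bu3SnCl, THF, 0 °C to rt (Barbier mode)
Reagents that add atoms: tributyltin chloride, CCCC[Sn](Cl)(CCCC)CCCC
Why: Barbier-type stannylation, where the allylic Grignard reagent is trapped by the tin chloride as it forms (which limits Wurtz coupling) and the two allyl termini are equivalent, so only one stannane can result.

Step 10
Reactants: 10 (1E,4S,5R,7R)-1-chloro-5,7-dimethyl-10-oxodec-1-en-4-yl acetate; 15 tributyl(2-benzylprop-2-en-1-yl)stannane
Product: 16 (1E,4S,5R,7R,10R)-12-benzyl-1-chloro-10-hydroxy-5,7-dimethyltrideca-1,12-dien-4-yl acetate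
Conditions: (S)-BINOL (20 mol%), Ti(OiPr)4 (10 mol%), 4 Å MS, CH2Cl2, −20 °C; aq. NaHCO3
Reagents that add atoms: none
Why: Keck asymmetric allylation, in which the catalyst formed from (S)-BINOL and Ti(OiPr)4 should direct the 2-substituted allylstannane to the Si face of the aldehyde and so set C10 as R under catalyst control, remote from the existing centres, as in additions of methallylstannane.

Step 11
Reactants: 16 (1E,4S,5R,7R,10R)-12-benzyl-1-chloro-10-hydroxy-5,7-dimethyltrideca-1,12-dien-4-yl acetate; 17 dibutyl ethenylboronate (dibutyl vinylboronate)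
Product: 19 (6R)-4-benzyl-2-butoxy-6-[(3R,5R,6S,8E)-6-acetoxy-9-chloro-3,5-dimethylnon-8-en-1-yl]-5,6-dihydro-2H-1,2-oxaborinine, via mixed vinylboronate 18 (not isolated)
Conditions: 17 (3 equiv), CH2Cl2, rt, 1 h; then second-generation Grubbs catalyst RuCl2(=CHPh)(PCy3)(H2IMes) (10 mol%), CH2Cl2 (0.01 M), 40 °C, argon sweep; volatiles and excess 17 removed under high vacuum, used crude
Reagents that add atoms: none
Why: Alcohol 16 exchanges one butoxy group of 17 to give the mixed boronic ester 18, the benzylidene of RuCl2(=CHPh)(PCy3)(H2IMes) is exchanged at the unhindered B-vinyl group to give a boryl-substituted ruthenium alkylidene, and this adds to the C12 methylidene in a [2+2] step, the ruthenacyclobutane then collapsing to the ring alkene with ethene as the only co-product. The closest known reaction type is the boronic-ester-tethered ring-closing metathesis of allylic and homoallylic alcohols with vinylboronates, of which the vinylsilyl ether version is the silicon counterpart. The ring O–B–C14=C12–C11–C10 (boron on C14, oxygen on C10) closes as a six-membered 5,6-dihydro-2H-1,2-oxaborinine by ring-closing metathesis, with both alkene carbons ending up endocyclic. No stereocentre is created; the C12=C14 geometry is dictated by the ring, because a six-membered ring can only hold boron and C11 cis, which is the side later taken by chlorine. The step needs chemoselectivity for the C12 methylidene over the C1=C2 chloroalkene, and the tether secures it by making closure intramolecular and six-membered, whereas the 1,2-disubstituted, electron-poor chloroalkene could only close a macrocycle and is intrinsically sluggish toward the catalyst. Excess 17 keeps the hydroxyl esterified, and its surplus vinyl groups should be harmless because vinylboronates homodimerise poorly.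

Step 12
Reactants: 19 (6R)-4-benzyl-2-butoxy-6-[(3R,5R,6S,8E)-6-acetoxy-9-chloro-3,5-dimethylnon-8-en-1-yl]-5,6-dihydro-2H-1,2-oxaborinine
Product: 20 (1E,4S,5R,7R,10R,12Z)-12-benzyl-1,13-dichloro-10-hydroxy-5,7-dimethyltrideca-1,12-dien-4-yl acetate
Conditions: CuCl2 (3 equiv), MeOH/H2O (1:1), 70 °C
Reagents that add atoms: copper dichloride, [Cu+2].[Cl-].[Cl-]
Why: Copper-mediated chlorodeboronation, in which the alkenyl group passes from boron to divalent copper with retention, a second CuCl2 oxidises it to a trivalent copper chloride and C–Cl reductive elimination places chlorine where boron stood (cis to C11), while the aqueous methanol cleaves the B–O bonds and frees the C10 hydroxyl.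

Step 13
Reactants: 20 (1E,4S,5R,7R,10R,12Z)-12-benzyl-1,13-dichloro-10-hydroxy-5,7-dimethyltrideca-1,12-dien-4-yl acetate
Product: 21 (1E,4S,5R,7R,10R,12Z)-12-benzyl-1,13-dichloro-5,7-dimethyltrideca-1,12-diene-4,10-diyl diacetate (CNP0493673.1)
Conditions: Ac2O, pyridine, DMAP (cat.), CH2Cl2, rt
Reagents that add atoms: acetic anhydride, CC(=O)OC(C)=O
Why: DMAP-catalysed acetylation of the C10 alcohol, which would also restore any C4 acetate lost to acidic methanol in step 12, completes the diacetate without touching either chloroalkene.

Compound list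

1 | 3,5-dimethylcyclohex-2-en-1-one (racemic) | CC1=CC(=O)CC(C)C1 | starting material
2 | cis-3,5-dimethylcyclohexan-1-one (meso, 3R,5S) | O=C1C[C@@H](C)C[C@@H](C)C1 | intermediate
3 | (E)-1,3-dichloropropene | ClC/C=C/Cl | starting material
4 | lithium (3R,5S)-3,5-dimethylcyclohex-1-en-1-olate (not isolated) | [Li]OC1=C[C@H](C)C[C@H](C)C1 | intermediate
5 | (2S,3R,5S)-2-[(2E)-3-chloroprop-2-en-1-yl]-3,5-dimethylcyclohexan-1-one | O=C1C[C@@H](C)C[C@@H](C)[C@@H]1C/C=C/Cl | intermediate
6 | (4S,6R,7S)-7-[(2E)-3-chloroprop-2-en-1-yl]-4,6-dimethyloxepan-2-one | O=C1C[C@@H](C)C[C@@H](C)[C@H](C/C=C/Cl)O1 | intermediate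
7 | (4S,6R,7S)-7-[(2E)-3-chloroprop-2-en-1-yl]-4,6-dimethyloxepan-2-ol (C2 epimers) | OC1C[C@@H](C)C[C@@H](C)[C@H](C/C=C/Cl)O1 | intermediate
8 | (1E,4S,5R,7R)-1-chloro-10-methoxy-5,7-dimethyldeca-1,9-dien-4-ol (9E/9Z) | COC=CC[C@@H](C)C[C@@H](C)[C@H](C/C=C/Cl)O | intermediate
9 | (1E,4S,5R,7R)-1-chloro-10-methoxy-5,7-dimethyldeca-1,9-dien-4-yl acetate (9E/9Z) | COC=CC[C@@H](C)C[C@@H](C)[C@H](C/C=C/Cl)OC(C)=O | intermediate
10 | (1E,4S,5R,7R)-1-chloro-5,7-dimethyl-10-oxodec-1-en-4-yl acetate | O=CCC[C@@H](C)C[C@@H](C)[C@H](C/C=C/Cl)OC(C)=O | intermediate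
11 | 3-chloro-2-(chloromethyl)prop-1-ene | ClCC(=C)CCl | starting material
12 | phenylmagnesium bromide | Br[Mg]c1ccccc1 | starting material
13 | [2-(chloromethyl)prop-2-en-1-yl]benzene | ClCC(=C)Cc1ccccc1 | intermediate
14 | (2-benzylprop-2-en-1-yl)magnesium chloride (not isolated) | Cl[Mg]CC(=C)Cc1ccccc1 | intermediate
15 | tributyl(2-benzylprop-2-en-1-yl)stannane | C=C(Cc1ccccc1)C[Sn](CCCC)(CCCC)CCCC | intermediate
16 | (1E,4S,5R,7R,10R)-12-benzyl-1-chloro-10-hydroxy-5,7-dimethyltrideca-1,12-dien-4-yl acetate | O[C@H](CC[C@@H](C)C[C@@H](C)[C@H](C/C=C/Cl)OC(C)=O)CC(=C)Cc1ccccc1 | intermediate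
17 | dibutyl ethenylboronate (dibutyl vinylboronate) | C=CB(OCCCC)OCCCC | starting material
18 | butyl (1E,4S,5R,7R,10R)-4-acetoxy-12-benzyl-1-chloro-5,7-dimethyltrideca-1,12-dien-10-yl ethenylboronate (not isolated) | C=CB(OCCCC)O[C@H](CC[C@@H](C)C[C@@H](C)[C@H](C/C=C/Cl)OC(C)=O)CC(=C)Cc1ccccc1 | intermediate
19 | (6R)-4-benzyl-2-butoxy-6-[(3R,5R,6S,8E)-6-acetoxy-9-chloro-3,5-dimethylnon-8-en-1-yl]-5,6-dihydro-2H-1,2-oxaborinine | CCCCOB1O[C@H](CC[C@@H](C)C[C@@H](C)[C@H](C/C=C/Cl)OC(C)=O)CC(Cc2ccccc2)=C1 | intermediate
20 | (1E,4S,5R,7R,10R,12Z)-12-benzyl-1,13-dichloro-10-hydroxy-5,7-dimethyltrideca-1,12-dien-4-yl acetate | O[C@H](CC[C@@H](C)C[C@@H](C)[C@H](C/C=C/Cl)OC(C)=O)C/C(=C\Cl)Cc1ccccc1 | intermediate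
21 | (1E,4S,5R,7R,10R,12Z)-12-benzyl-1,13-dichloro-5,7-dimethyltrideca-1,12-diene-4,10-diyl diacetate | CC(=O)O[C@H](CC[C@@H](C)C[C@@H](C)[C@H](C/C=C/Cl)OC(C)=O)C/C(=C\Cl)Cc1ccccc1 | target

Total step count: 13. Longest linear sequence: 11 steps (steps 1 to 7, then 10 to 13); steps 8 and 9 prepare the stannane in a side branch.

Steps most likely to fail

Step 11. The B–O tether is formed reversibly and is moisture-sensitive, so the concentration of the mixed ester may stay low, and closure to a trisubstituted alkenylboron may stall while the catalyst is slowly consumed at the chloroalkene. The fallback replaces boron by a robust, purifiable silicon tether and sets out from 16. Silylation with chloro(dimethyl)vinylsilane and imidazole in CH2Cl2 should give the dimethyl(vinyl)silyl ether F1. Ring-closing metathesis of this defined substrate with the same ruthenium catalyst under high dilution should give the cyclic alkenylsiloxane F2, with silicon held cis to C11 by the six-membered ring. Ring-opening iododesilylation with N-iodosuccinimide in hexafluoroisopropanol, with an AcOH/THF/H2O work-up that hydrolyses the residual O–Si bond without touching the C4 acetate, should give the alkenyl iodide F3 with retention. Copper-catalysed vinylic halogen exchange (CuI, trans-N,N'-dimethylcyclohexane-1,2-diamine, Me4NCl, EtOH, 110 °C), again with retention, brings the route back at 20.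

Step 12. Protodeboronation of the hindered alkenylboron, or erosion of the alkene geometry in hot acidic aqueous copper medium, may compete with chlorine transfer. The fallback is metal-free and sets out from 19. Treatment with KHF2 in aqueous methanol should give the potassium alkenyltrifluoroborate F4, with the C10 hydroxyl free. Electrophilic ipso-chlorination with trichloroisocyanuric acid in EtOAc/H2O at rt should then replace boron by chlorine at the same position, and the route is rejoined at 20.

Step 2. Discrimination between the enantiotopic α-hydrogens may be incomplete, and proton exchange between the enolate and the alkylated ketone during the slower alkylation may erode enantiomeric purity or lead to double alkylation; lost enantiomeric purity cannot be repaired cleanly later. The fallback uses auxiliary control in place of reagent control and sets out from 2. Condensation with (R)-1-amino-2-(methoxymethyl)pyrrolidine should give the RAMP hydrazone F5. Deprotonation with LiN(iPr)2 in THF and alkylation with 3 at −100 °C should give the alkylated hydrazone F6. The auxiliary should fix the new centre as 2S, and the substrate preference for entry trans to the neighbouring methyl makes the (2S,3R,5S) isomer the matched product. The diastereomer from alkylation at the other α-carbon is removed by chromatography at this stage. Mild two-phase cleavage with aqueous oxalic acid and ether returns the route at 5.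

Further compounds

F1 | step 11 | (1E,4S,5R,7R,10R)-12-benzyl-1-chloro-10-[dimethyl(vinyl)silyloxy]-5,7-dimethyltrideca-1,12-dien-4-yl acetate | C=C[Si](C)(C)O[C@H](CC[C@@H](C)C[C@@H](C)[C@H](C/C=C/Cl)OC(C)=O)CC(=C)Cc1ccccc1
F2 | step 11 | (6R)-4-benzyl-2,2-dimethyl-6-[(3R,5R,6S,8E)-6-acetoxy-9-chloro-3,5-dimethylnon-8-en-1-yl]-5,6-dihydro-2H-1,2-oxasiline | C[Si]1(C)O[C@H](CC[C@@H](C)C[C@@H](C)[C@H](C/C=C/Cl)OC(C)=O)CC(Cc2ccccc2)=C1
F3 | step 11 | (1E,4S,5R,7R,10R,12Z)-12-benzyl-1-chloro-10-hydroxy-13-iodo-5,7-dimethyltrideca-1,12-dien-4-yl acetate | O[C@H](CC[C@@H](C)C[C@@H](C)[C@H](C/C=C/Cl)OC(C)=O)C/C(=C\I)Cc1ccccc1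
F4 | step 12 | potassium alkenyltrifluoroborate with the skeleton of 20, BF3K on C14 cis to C11 in place of chlorine, C10 hydroxyl free | O[C@H](CC[C@@H](C)C[C@@H](C)[C@H](C/C=C/Cl)OC(C)=O)C/C(=C\[B-](F)(F)F)Cc1ccccc1.[K+]
F5 | step 2 | RAMP hydrazone of cis-3,5-dimethylcyclohexan-1-one | COC[C@H]1CCCN1N=C1C[C@@H](C)C[C@@H](C)C1
F6 | step 2 | RAMP hydrazone of (2S,3R,5S)-2-[(2E)-3-chloroprop-2-en-1-yl]-3,5-dimethylcyclohexan-1-one | COC[C@H]1CCCN1N=C1C[C@@H](C)C[C@@H](C)[C@@H]1C/C=C/Cl
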